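## Retrosynthetic overview

- The strategy rests on one structural feature. O1, C3=C4, ring A (C4a to C8a), the C7 oxygen and the C8 prenyl group of the target are those of the coumarin osthole. The two bicycles differ only at C2, a lactone carbonyl in osthole and the gem-dimethyl carbon in the target.
- Key disconnection: the two C2–CH3 bonds and the O1–C2 bond. Double methyl addition to the lactone and cyclodehydration form the 2,2-dimethyl-2H-pyran (ring B), the only ring made in the route.
- The side chain is cut at C6–C(=O), by formylation of the one activated free position of ring A (para to O1, ortho to the C7 oxygen). It is cut again at C(=O)–CH2, by addition of a silyl-protected 4-hydroxyphenethyl Grignard reagent and oxidation.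
- The C7 methyl ether is cleaved late by chelation to the new C6 ketone, and the silyl ether is removed last.

Key step: step 1

Remark: the target has no stereocentre, so no stereocontrol is needed; the carbinol centre formed in step 4 is racemic and is erased in step 5.

## Route

Step 1
Reactants: 1 osthole [7-methoxy-8-(3-methylbut-2-en-1-yl)-2H-chromen-2-one]; 2 methyllithium
Product: 5 7-methoxy-2,2-dimethyl-8-(3-methylbut-2-en-1-yl)-2H-chromene, via lithium Z-enone phenoxide 3 (not isolated), via Z-diol 4 (not isolated)
Conditions: MeLi (3.5 equiv), THF, −78 to 0 °C; sat. aq. NH4Cl; crude diol, PPTS (10 mol %), CH2Cl2, rt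
Reagents that add atoms: methyllithium, [Li]C
Why: Methyllithium adds to the lactone carbonyl C2 of 1, the tetrahedral intermediate collapses with loss of the O1 phenoxide to the Z-enone 3, and the ketone of 3 takes a second methyl in the 1,2-sense to give, after protonation, the Z tertiary allylic alcohol 4. Pyridinium p-toluenesulfonate then ionises the tertiary, aryl-conjugated allylic carbinol and the phenolic O1 captures C2; this six-membered closure of ring B by O1–C2 bond formation is equivalent to oxa-6π electrocyclisation of the ortho-quinone methide and is made easy by the Z geometry inherited from the coumarin. The closest known reaction type is the conversion of coumarins into 2,2-dimethyl-2H-chromenes by excess methyl Grignard reagent or methyllithium followed by acid cyclodehydration. No stereocentre is created, because C2 carries two identical methyl groups. The step needs 1,2- rather than 1,4-addition, which the hard organolithium and the phenoxide-conjugated, electron-rich enone of 3 should secure. It also needs closure through O1–C2 rather than addition of the phenol to the C8 prenyl alkene, which the far easier ionisation of the doubly stabilised carbinol under weak acid should secure.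

Step 2
Reactants: 5 7-methoxy-2,2-dimethyl-8-(3-methylbut-2-en-1-yl)-2H-chromene
Product: 6 7-methoxy-2,2-dimethyl-8-(3-methylbut-2-en-1-yl)-2H-chromene-6-carbaldehyde
Conditions: POCl3 (1.5 equiv), DMF, 0 to 60 °C; then aq. NaOAc, rt
Reagents that add atoms: N,N-dimethylformamide, CN(C)C=O; water, O
Why: Vilsmeier–Haack formylation should go to C6, the only free ring position that is para to O1 and ortho to the C7 methoxy group (C5 is meta to both oxygens), and the weakly electrophilic chloroiminium ion should leave the prenyl alkene untouched.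

Step 3
Reactants: 7 4-(2-bromoethyl)phenol
Product: 8 [4-(2-bromoethyl)phenoxy](tert-butyl)dimethylsilane
Conditions: TBSCl (1.1 equiv), imidazole (2 equiv), CH2Cl2, 0 °C to rt
Reagents that add atoms: tert-butyldimethylsilyl chloride, CC(C)(C)[Si](C)(C)Cl
Why: Imidazole-mediated silylation of the phenol is a standard protection, and the weak base should not trigger displacement of the primary bromide by the phenoxide.

Step 4
Reactants: 8 [4-(2-bromoethyl)phenoxy](tert-butyl)dimethylsilane; 6 7-methoxy-2,2-dimethyl-8-(3-methylbut-2-en-1-yl)-2H-chromene-6-carbaldehyde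
Product: 10 racemic 3-[4-(tert-butyldimethylsilyloxy)phenyl]-1-[7-methoxy-2,2-dimethyl-8-(3-methylbut-2-en-1-yl)-2H-chromen-6-yl]propan-1-ol, via Grignard reagent 9 (not isolated)
Conditions: 8 (1.5 equiv), Mg turnings, I2 (cat.), THF, rt to 45 °C; then 6, THF, 0 °C to rt; sat. aq. NH4Cl
Reagents that add atoms: none
Why: Grignard addition of a stable primary phenethylmagnesium bromide to an aromatic aldehyde forms the C(carbinol)–CH2 bond; the new carbinol centre is formed racemic without control because step 5 removes it.

Step 5
Reactants: 10 racemic 3-[4-(tert-butyldimethylsilyloxy)phenyl]-1-[7-methoxy-2,2-dimethyl-8-(3-methylbut-2-en-1-yl)-2H-chromen-6-yl]propan-1-ol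
Product: 11 3-[4-(tert-butyldimethylsilyloxy)phenyl]-1-[7-methoxy-2,2-dimethyl-8-(3-methylbut-2-en-1-yl)-2H-chromen-6-yl]propan-1-one
Conditions: Dess–Martin periodinane (1.3 equiv), pyridine (3 equiv), CH2Cl2, 0 °C to rt
Reagents that add atoms: none
Why: Dess–Martin oxidation of a secondary benzylic alcohol under pyridine buffering should give the aryl ketone without touching either alkene and without ionising the electron-rich benzylic carbinol.

Step 6
Reactants: 11 3-[4-(tert-butyldimethylsilyloxy)phenyl]-1-[7-methoxy-2,2-dimethyl-8-(3-methylbut-2-en-1-yl)-2H-chromen-6-yl]propan-1-one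
Product: 12 3-[4-(tert-butyldimethylsilyloxy)phenyl]-1-[7-hydroxy-2,2-dimethyl-8-(3-methylbut-2-en-1-yl)-2H-chromen-6-yl]propan-1-one
Conditions: MgI2·OEt2 (3 equiv), toluene, 70 °C; then cold 0.5 M HCl
Reagents that add atoms: none
Why: Chelation-directed demethylation: magnesium bound between the C6 ketone oxygen and the doubly ortho-substituted C7 methoxy oxygen activates only that ether for SN2 attack of iodide at the methyl group, so the pyran oxygen and the remote silyl ether, which cannot chelate, should be spared (any loss of the silyl group here would converge in step 7).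

Step 7
Reactants: 12 3-[4-(tert-butyldimethylsilyloxy)phenyl]-1-[7-hydroxy-2,2-dimethyl-8-(3-methylbut-2-en-1-yl)-2H-chromen-6-yl]propan-1-one
Product: 13 1-[7-hydroxy-2,2-dimethyl-8-(3-methylbut-2-en-1-yl)-2H-chromen-6-yl]-3-(4-hydroxyphenyl)propan-1-one (CNP0163015.0)
Conditions: TBAF (1.2 equiv), AcOH (1.2 equiv), THF, 0 °C
Reagents that add atoms: none
Why: Fluoride cleavage of an aryl silyl ether under acetic acid buffering is fast and mild, and it should leave the hydrogen-bonded ortho-hydroxy ketone, the chromene and the prenyl group intact.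

## Compound list

1 | osthole, 7-methoxy-8-(3-methylbut-2-en-1-yl)-2H-chromen-2-one | COc1ccc2ccc(=O)oc2c1CC=C(C)C | starting material
2 | methyllithium | [Li]C | starting material
3 | lithium 3-methoxy-2-(3-methylbut-2-en-1-yl)-6-[(1Z)-3-oxobut-1-en-1-yl]phenoxide | COc1ccc(/C=C\C(C)=O)c([O-])c1CC=C(C)C.[Li+] | intermediate (not isolated)
4 | 6-[(1Z)-3-hydroxy-3-methylbut-1-en-1-yl]-3-methoxy-2-(3-methylbut-2-en-1-yl)phenol | COc1ccc(/C=C\C(C)(C)O)c(O)c1CC=C(C)C | intermediate (not isolated)
5 | 7-methoxy-2,2-dimethyl-8-(3-methylbut-2-en-1-yl)-2H-chromene | COc1ccc2C=CC(C)(C)Oc2c1CC=C(C)C | intermediate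
6 | 7-methoxy-2,2-dimethyl-8-(3-methylbut-2-en-1-yl)-2H-chromene-6-carbaldehyde | COc1c(C=O)cc2C=CC(C)(C)Oc2c1CC=C(C)C | intermediate
7 | 4-(2-bromoethyl)phenol | Oc1ccc(CCBr)cc1 | starting material
8 | [4-(2-bromoethyl)phenoxy](tert-butyl)dimethylsilane | CC(C)(C)[Si](C)(C)Oc1ccc(CCBr)cc1 | intermediate
9 | {2-[4-(tert-butyldimethylsilyloxy)phenyl]ethyl}magnesium bromide | CC(C)(C)[Si](C)(C)Oc1ccc(CC[Mg]Br)cc1 | intermediate (not isolated)
10 | racemic 3-[4-(tert-butyldimethylsilyloxy)phenyl]-1-[7-methoxy-2,2-dimethyl-8-(3-methylbut-2-en-1-yl)-2H-chromen-6-yl]propan-1-ol | COc1c(C(O)CCc3ccc(O[Si](C)(C)C(C)(C)C)cc3)cc2C=CC(C)(C)Oc2c1CC=C(C)C | intermediate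
11 | 3-[4-(tert-butyldimethylsilyloxy)phenyl]-1-[7-methoxy-2,2-dimethyl-8-(3-methylbut-2-en-1-yl)-2H-chromen-6-yl]propan-1-one | COc1c(C(=O)CCc3ccc(O[Si](C)(C)C(C)(C)C)cc3)cc2C=CC(C)(C)Oc2c1CC=C(C)C | intermediate
12 | 3-[4-(tert-butyldimethylsilyloxy)phenyl]-1-[7-hydroxy-2,2-dimethyl-8-(3-methylbut-2-en-1-yl)-2H-chromen-6-yl]propan-1-one | CC(C)=CCc1c(O)c(C(=O)CCc2ccc(O[Si](C)(C)C(C)(C)C)cc2)cc2c1OC(C)(C)C=C2 | intermediate
13 | 1-[7-hydroxy-2,2-dimethyl-8-(3-methylbut-2-en-1-yl)-2H-chromen-6-yl]-3-(4-hydroxyphenyl)propan-1-one | CC(C)=CCc1c(O)c(C(=O)CCc2ccc(O)cc2)cc2c1OC(C)(C)C=C2 | target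

## Step count and risks

Total step count: 7. Longest linear sequence: 6 steps (steps 1, 2, 4, 5, 6, 7); step 3 is a one-step side branch.

Steps most likely to fail:

**Step 1.** The second methyl addition may stall because methyllithium enolises the methyl ketone of 3. Conjugate methyl addition at C4 may compete before the lactone opens. The new phenol may also add to the prenyl alkene during the acid treatment.
Fallback: each C–C bond is formed in a separate operation on an aldehyde or ketone instead of on the lactone. From 1, iBu2AlH (CH2Cl2, −78 °C) should stop at the lactol 7-methoxy-8-(3-methylbut-2-en-1-yl)-2H-chromen-2-ol F1. Methyllithium 2 (THF, −78 to 0 °C) adds to its open Z-hydroxy-enal form to give racemic 6-[(1Z)-3-hydroxybut-1-en-1-yl]-3-methoxy-2-(3-methylbut-2-en-1-yl)phenol F2, which is handled without acid. MnO2 (CH2Cl2, rt) oxidises the allylic alcohol, and the Z-enone is held by the neighbouring phenol as the hemiketal 7-methoxy-2-methyl-8-(3-methylbut-2-en-1-yl)-2H-chromen-2-ol F3. The second methyl is then delivered by the weakly basic MeCeCl2 (from 2 and CeCl3, THF, −78 °C). This returns to the route at diol 4, which is closed to 5 with PPTS as in step 1.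

**Step 6.** The Lewis acid may induce cyclisation of the prenyl group onto the freed C7 oxygen or opening of the pyran ring, or the ether cleavage may stay incomplete.
Fallback: the deprotection order is reversed and the methyl group is removed by basic SN2 dealkylation, so the C7 oxygen is released as a phenoxide that cannot cyclise. From 11, TBAF/AcOH (THF, 0 °C) removes the silyl group first to give 3-(4-hydroxyphenyl)-1-[7-methoxy-2,2-dimethyl-8-(3-methylbut-2-en-1-yl)-2H-chromen-6-yl]propan-1-one F6. NaSEt (DMF, 100 to 120 °C) then attacks the methyl group of the hindered, acyl-activated ether, and mild acidification returns to the route at 13.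

**Step 2.** The chloroiminium electrophile or adventitious acid may attack the styrene-like C3=C4 bond of the chromene, leading to C3 substitution or oligomerisation instead of formylation at C6.
Fallback: formylation is directed by a magnesium phenoxide under basic conditions. From 5, NaSEt (DMF, reflux) cleaves the methyl ether to 2,2-dimethyl-8-(3-methylbut-2-en-1-yl)-2H-chromen-7-ol F4. MgCl2/Et3N/paraformaldehyde (MeCN, reflux) formylates the only free ortho position, C6, to give 7-hydroxy-2,2-dimethyl-8-(3-methylbut-2-en-1-yl)-2H-chromene-6-carbaldehyde F5. MeI/K2CO3 (acetone, rt) re-methylates the phenol and returns to the route at 6.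

## Further compounds

F1 | step 1 | racemic 7-methoxy-8-(3-methylbut-2-en-1-yl)-2H-chromen-2-ol | COc1ccc2C=CC(O)Oc2c1CC=C(C)C
F2 | step 1 | racemic 6-[(1Z)-3-hydroxybut-1-en-1-yl]-3-methoxy-2-(3-methylbut-2-en-1-yl)phenol | COc1ccc(/C=C\C(C)O)c(O)c1CC=C(C)C
F3 | step 1 | racemic 7-methoxy-2-methyl-8-(3-methylbut-2-en-1-yl)-2H-chromen-2-ol | COc1ccc2C=CC(C)(O)Oc2c1CC=C(C)C
F4 | step 2 | 2,2-dimethyl-8-(3-methylbut-2-en-1-yl)-2H-chromen-7-ol | CC(C)=CCc1c(O)ccc2C=CC(C)(C)Oc12
F5 | step 2 | 7-hydroxy-2,2-dimethyl-8-(3-methylbut-2-en-1-yl)-2H-chromene-6-carbaldehyde | CC(C)=CCc1c(O)c(C=O)cc2C=CC(C)(C)Oc12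
F6 | step 6 | 3-(4-hydroxyphenyl)-1-[7-methoxy-2,2-dimethyl-8-(3-methylbut-2-en-1-yl)-2H-chromen-6-yl]propan-1-one | COc1c(C(=O)CCc3ccc(O)cc3)cc2C=CC(C)(C)Oc2c1CC=C(C)C
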